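| setting | alder | ash | flask |
|---|---|---|---|
| Z | 20 mM | 10 mM | 20 mM |
| J | 6 mM | 6 mM | 6.00 mM |
| E | 0.50 mM | 0.50 mM | 0.50 mM |
| remark | the very flask that is asked about, followed so far | run made earlier |  |
| time |  |  | 10 h |

- alder (time / h: L / %): 0.133: 49.7; 0.250: 61.8; 0.417: 65.3; 0.667: 67.1; 1.00: 64.0; 2.00: 61.8; 3.00: 59.6
- ash (time / h: L / %): 0.133: 51.5; 0.250: 65.7; 0.667: 74.2; 1.33: 72.4; 2.50: 68.5; 5.00: 66.6; 10.0: 66.4

(standard deviation of a reading: 0.5 percentage points)

- the analysis behind the earlier runs scatters by 0.5 percentage points, standard deviation

1. the moment within 10 h at which there is most L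
2. the amount of L, in percent of the Z charged, at that time

- I began with the easiest step, the first alder reading, where the monomer Z had given 49.7% of L, the monomer in chains, after 0.133 h. Counting that L as Z gone gave 0.134 h as the Z half-life, the time in which the opening rate halves Z.
- The first setting was the Z charge. If uptake was pseudo-first-order, half the charge should keep the same half-life, and the ash run gave 0.127 h. Its highest reading of L was 74.2%, above the 67.1% of alder.
- The second setting was the time. Alder's highest reading came at 0.667 h, or 4.98 Z half-lives, and by 3.00 h L read 59.6%, so I committed to that count and to about 67.1%, a reading with its scatter.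
- The initiator E and the further species J had the same charges in both runs, so I had no pair of runs to compare for either setting.
- The forecast said 0.55 h and 66.3%, earlier and lower than my reckoning, placing the peak “where fast growth meets slow loss”.
- The alder flask gave 66.0% at 0.558 h, which is 4.16 Z half-lives.

    Z + E → G + L (k = 3.50 L mol⁻¹ s⁻¹)
    Z + G → L + G, rate k2*[G]*[Z] (k = 4.10 L mol⁻¹ s⁻¹)
    G + J → D (k = 0.180 L mol⁻¹ s⁻¹)
    Z + L → Q (k = 0.0200 L mol⁻¹ s⁻¹)

- Here G is the living end, D is what G and J form, and Q is the other product. In the alder flask at 0.0842 h, G had a half-life of 0.18 h by its step with J, longer than the Z half-life, so 1.36 Z half-lives fitted into one of G. For a neighbour flask with 0.30 mM of E, I reckoned the Z half-life as inversely proportional to E, which gave 0.224 h, so 0.804 of these fitted into G's 0.18 h, and that flask reached 48.0% of L and ended with 71.4% of the Z charged as Q.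

(All runs are simulated from invented constants, noise included.)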